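**Plan**

- Retrosynthesis: the C2 stereocentre is removed first (flavanone back to flavone), then ring C is cut at C4a–C4, C4–C3 and O1–C2. This works because C4 is an isolated carbonyl carbon held only by C4a of ring A and by C3, and O1 sits on C8a next to C4a, so ring C reduces to an ortho-iodophenol (I on C4a, OH on C8a), CO (C4) and an arylacetylene (C3, C2, ring B).
- Ring A is then cut at C8–CH2 (alkylzinc plus aryl iodide), and the side chain at the bond between its stereogenic carbon and the prenyl CH2 (auxiliary-controlled alkylation).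
- Forward: side-chain iodide (steps 1–4) and ring A iodide (5–6) are joined (7); the prenyl alkene becomes the tertiary alcohol (8–9); C4a is iodinated and the two phenols are told apart (10–12); the ring B alkyne is made (13–14); ring C is closed (15); C2=C3 is reduced and the silyl groups are removed (16–17).
- Stereochemistry: the side-chain centre comes from (S)-4-benzyloxazolidinone in step 2 and is not touched again; C2 comes from ligand-controlled copper hydride addition to the flavone in step 16.

Key step: step 15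

Remark: the side-chain centre keeps one spatial arrangement throughout; it is labelled (S) in 7–9, 14 and 16 and (R) elsewhere only because the CIP priorities of its substituents change.

Assumption: (S)-DTBM-SEGPHOS is taken as the ligand antipode that leads to (2S); the sense is to be fixed on a model flavone first and the antipode used if it proves reversed.

**Route**

Step 1
Reactants: 1 (S)-4-benzyl-1,3-oxazolidin-2-one; 2 3-methylbut-2-enoyl chloride
Product: 4 (S)-4-benzyl-3-(3-methylbut-2-enoyl)-1,3-oxazolidin-2-one, via lithium oxazolidinide 3 (not isolated)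
Conditions: n-BuLi, THF, −78 °C; then 2, −78 to 0 °C
Reagents that add atoms: none
Why: N-acylation of the lithiated oxazolidinone with an acid chloride is the standard way to load an Evans auxiliary and should leave the conjugated alkene untouched at low temperature.

Step 2
Reactants: 4 (S)-4-benzyl-3-(3-methylbut-2-enoyl)-1,3-oxazolidin-2-one; 5 1-bromo-3-methylbut-2-ene (prenyl bromide)
Product: 7 (S)-4-benzyl-3-[(2S)-5-methyl-2-(prop-1-en-2-yl)hex-4-enoyl]-1,3-oxazolidin-2-one, via sodium dienolate 6 (not isolated)
Conditions: NaN(SiMe3)2, THF, −78 °C; then 5, −78 to −40 °C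
Reagents that add atoms: none
Why: Evans asymmetric alkylation in its deconjugative form, in which γ-deprotonation gives the chelated (Z)-dienolate 6 that should be alkylated at Cα on the face opposite the benzyl group, setting the isopropenyl-bearing centre (auxiliary control).

Step 3
Reactants: 7 (S)-4-benzyl-3-[(2S)-5-methyl-2-(prop-1-en-2-yl)hex-4-enoyl]-1,3-oxazolidin-2-one
Product: 8 (2S)-5-methyl-2-(prop-1-en-2-yl)hex-4-en-1-ol [(S)-lavandulol]
Conditions: LiBH4, THF, 0 °C to rt
Reagents that add atoms: none
Why: Reductive removal of the auxiliary by hydride attack at the exocyclic imide carbonyl should give the primary alcohol without base, so neither alkene nor the α-centre is disturbed and 1 is returned.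

Step 4
Reactants: 8 (S)-lavandulol
Product: 9 (3S)-3-(iodomethyl)-2,6-dimethylhepta-1,5-diene [(S)-lavandulyl iodide]
Conditions: PPh3, I2, imidazole, CH2Cl2, 0 °C to rt
Reagents that add atoms: iodine, II
Why: Appel-type iodination replaces the primary hydroxyl by SN2 displacement at a CH2 that is not stereogenic, so the neighbouring centre is unaffected.

Step 5
Reactants: 10 5-methoxybenzene-1,3-diol (5-methoxyresorcinol)
Product: 11 1-methoxy-3,5-bis(methoxymethoxy)benzene
Conditions: MOMCl, i-Pr2NEt, CH2Cl2, 0 °C to rt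
Reagents that add atoms: chloromethyl methyl ether, COCCl
Why: O-alkylation of both phenols installs the two acetal groups that later direct metalation to the carbon between them.

Step 6
Reactants: 11 1-methoxy-3,5-bis(methoxymethoxy)benzene
Product: 13 2-iodo-5-methoxy-1,3-bis(methoxymethoxy)benzene, via aryllithium 12 (not isolated)
Conditions: n-BuLi, THF, 0 °C; then I2, −78 °C to rt
Reagents that add atoms: iodine, II
Why: Directed ortho-metalation should remove the C–H flanked by both OCH2OMe groups, the most acidic and best-coordinated position, and the iodine quench places the halide at the future C8.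

Step 7
Reactants: 9 (S)-lavandulyl iodide; 13 2-iodo-5-methoxy-1,3-bis(methoxymethoxy)benzene
Product: 15 5-methoxy-1,3-bis(methoxymethoxy)-2-[(2R)-5-methyl-2-(prop-1-en-2-yl)hex-4-en-1-yl]benzene, via alkylzinc iodide 14 (not isolated)
Conditions: Zn dust (activated), LiCl, THF, 35 °C; then 13, Pd(OAc)2 (3 mol %), SPhos (6 mol %), THF, 50 °C
Reagents that add atoms: none
Why: Negishi coupling, in which zinc insertion into the primary C–I bond gives 14 that should transmetalate to the arylpalladium species from 13, the bulky electron-rich biarylphosphine favouring reductive elimination over β-hydride loss while the stereocentre, one carbon away from the reacting CH2, is not involved.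

Step 8
Reactants: 15 5-methoxy-1,3-bis(methoxymethoxy)-2-[(2R)-5-methyl-2-(prop-1-en-2-yl)hex-4-en-1-yl]benzene
Product: 16 2-{(2S)-2-[(3,3-dimethyloxiran-2-yl)methyl]-3-methylbut-3-en-1-yl}-5-methoxy-1,3-bis(methoxymethoxy)benzene (both configurations at the oxirane CH)
Conditions: mCPBA (1.05 equiv), CH2Cl2, −20 °C
Reagents that add atoms: 3-chloroperoxybenzoic acid, O=C(OO)c1cccc(Cl)c1
Why: Prilezhaev epoxidation follows alkene nucleophilicity, so the trisubstituted prenyl alkene should react before the 1,1-disubstituted isopropenyl group and the arene, and the new oxirane centre is erased in step 9.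

Step 9
Reactants: 16 epoxide
Product: 17 (5R)-5-{[4-methoxy-2,6-bis(methoxymethoxy)phenyl]methyl}-2,6-dimethylhept-6-en-2-ol
Conditions: LiEt3BH, THF, 0 °C to rt
Reagents that add atoms: none
Why: Hydride opening of the epoxide is an SN2 process at the less substituted oxirane carbon, which should leave the oxygen on the dimethyl-substituted carbon and give the tertiary alcohol of the side chain.

Step 10
Reactants: 17 tertiary alcohol
Product: 18 (5R)-5-{[3-iodo-4-methoxy-2,6-bis(methoxymethoxy)phenyl]methyl}-2,6-dimethylhept-6-en-2-ol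
Conditions: N-iodosuccinimide (1.05 equiv), MeCN, 0 °C, dark
Reagents that add atoms: N-iodosuccinimide, O=C1CCC(=O)N1I
Why: Electrophilic aromatic iodination, in which the two remaining ring positions are equivalent and each is activated by three oxygen substituents, so one mono-iodide should form faster than any reaction at the isopropenyl group.

Step 11
Reactants: 18 aryl iodide bis(methoxymethyl) ether
Product: 20 4-iodo-5-methoxy-2-{(2R)-5-methyl-2-(prop-1-en-2-yl)-5-[(trimethylsilyl)oxy]hexyl}benzene-1,3-diol, via tris(trimethylsilyl) ether 19 (not isolated)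
Conditions: Me3SiOTf, 2,2'-bipyridyl, CH2Cl2, 0 °C to rt; then NaHCO3, MeOH, 0 °C
Reagents that add atoms: trimethylsilyl trifluoromethanesulfonate, C[Si](C)(C)OS(=O)(=O)C(F)(F)F
Why: Silyl-triflate-mediated acetal cleavage buffered by bipyridyl turns the aryl methoxymethyl ethers into aryl silyl ethers and silylates the tertiary alcohol, and bicarbonate methanolysis should then cleave only the labile aryl–O–Si bonds, so the isopropenyl/phenol pair never meets a protic acid and the tertiary alcohol stays masked.

Step 12
Reactants: 20 iodoresorcinol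
Product: 21 6-iodo-5-methoxy-2-{(2R)-5-methyl-2-(prop-1-en-2-yl)-5-[(trimethylsilyl)oxy]hexyl}-3-[(triisopropylsilyl)oxy]phenol
Conditions: i-Pr3SiCl (1.05 equiv), imidazole, DMF, 0 °C to rt
Reagents that add atoms: chlorotri(propan-2-yl)silane, CC(C)[Si](Cl)(C(C)C)C(C)C
Why: Silylation with a bulky silyl chloride is sterically controlled, so the hydroxyl with a free ortho C–H should react in preference to the one wedged between iodine and the benzylic CH2, leaving free exactly the hydroxyl that becomes O1.

Step 13
Reactants: 22 4-hydroxy-2-methoxybenzaldehyde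
Product: 23 2-methoxy-4-[(triisopropylsilyl)oxy]benzaldehyde
Conditions: i-Pr3SiCl, imidazole, DMF, rt
Reagents that add atoms: chlorotri(propan-2-yl)silane, CC(C)[Si](Cl)(C(C)C)C(C)C
Why: Standard phenol silylation, the triisopropylsilyl ether being chosen to survive hot diethylamine and to leave with fluoride at the end.

Step 14
Reactants: 23 2-methoxy-4-[(triisopropylsilyl)oxy]benzaldehyde
Product: 24 (4-ethynyl-3-methoxyphenoxy)triisopropylsilane
Conditions: Me3SiCHN2, n-BuLi, THF, −78 °C; then 23, −78 °C to rt
Reagents that add atoms: (trimethylsilyl)diazomethane, C[Si](C)(C)C=[N+]=[N-]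
Why: Colvin rearrangement, in which the lithiated diazo reagent adds to the aldehyde and Peterson-type loss of silanolate and then of nitrogen gives an alkylidene carbene whose 1,2-hydrogen shift should deliver the terminal arylacetylene without conditions that cleave the aryl silyl ether.

Step 15
Reactants: 21 ring A iodophenol; 24 ring B alkyne; 25 carbon monoxide
Product: 28 5-methoxy-2-{2-methoxy-4-[(triisopropylsilyl)oxy]phenyl}-8-{(2R)-5-methyl-2-(prop-1-en-2-yl)-5-[(trimethylsilyl)oxy]hexyl}-7-[(triisopropylsilyl)oxy]-4H-chromen-4-one, via ynone 26 (not isolated), via enaminone 27 (not isolated)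
Conditions: PdCl2(PPh3)2 (5 mol %), CO (20 atm), Et2NH, 120 °C
Reagents that add atoms: none
Why: Zerovalent palladium formed in situ from PdCl2(PPh3)2 inserts into the C4a–I bond of 21, CO insertion gives the aroyl complex of divalent palladium, and amine-assisted alkynylation by 24 with reductive elimination gives ynone 26 (C4a–C4 and C4–C3). Diethylamine then adds to C2 of the ynone to give enaminone 27, and the C8a hydroxyl displaces the amine by addition–elimination at C2, forming O1–C2. The closest known reaction type is the palladium-catalysed carbonylative Sonogashira coupling and annulation of ortho-iodophenols with terminal arylacetylenes to flavones. Ring C closes in a 6-endo mode (6-endo-trig on the enaminone, formally 6-endo-dig on the ynone) and no stereocentre is formed. The step needs CO insertion before alkynylation (otherwise a 2-arylbenzofuran) and 6-endo rather than 5-exo closure (otherwise an aurone); the electron-rich arylpalladium species should take up CO readily under pressure, and the secondary amine routes the ynone through an enaminone that can only be attacked at C2. Only the hydroxyl on C8a is free and ortho to the new acyl group, the other phenol being a silyl ether, so a single chromone regioisomer is possible.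

Step 16
Reactants: 28 flavone
Product: 30 (2S)-5-methoxy-2-{2-methoxy-4-[(triisopropylsilyl)oxy]phenyl}-8-{(2R)-5-methyl-2-(prop-1-en-2-yl)-5-[(trimethylsilyl)oxy]hexyl}-7-[(triisopropylsilyl)oxy]-2,3-dihydro-4H-chromen-4-one, via silyl enol ether 29 (not isolated)
Conditions: Cu(OAc)2 (5 mol %), (S)-DTBM-SEGPHOS (5.5 mol %), (EtO)2MeSiH, toluene, 0 °C to rt; then aqueous NaHCO3
Reagents that add atoms: none
Why: Copper hydride asymmetric conjugate reduction, in which the bisphosphine–CuH complex should deliver hydride to C2 of the chromone enone on the face chosen by the ligand (catalyst control, giving 2S), the enolate being held as silyl enol ether 29, which shields C4 from further reduction until work-up, while the isolated alkene and the silyl ethers stay inert.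

Step 17
Reactants: 30 (2S)-flavanone tris(silyl) ether
Product: 31 (2S)-7-hydroxy-2-(4-hydroxy-2-methoxyphenyl)-8-[(2R)-5-hydroxy-5-methyl-2-(prop-1-en-2-yl)hexyl]-5-methoxy-2,3-dihydro-4H-chromen-4-one
Conditions: Bu4NF, AcOH, THF, 0 °C to rt
Reagents that add atoms: none
Why: Fluoride-mediated desilylation buffered with acetic acid should cleave the two aryl triisopropylsilyl ethers and the tertiary trimethylsilyl ether without building up free phenoxide or strong acid, so the C2 centre (retro-oxa-Michael) and the isopropenyl and tertiary alcohol groups are preserved.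

**Compound list**

1 | (S)-4-benzyl-1,3-oxazolidin-2-one | O=C1N[C@@H](Cc2ccccc2)CO1 | starting material
2 | 3-methylbut-2-enoyl chloride | CC(C)=CC(=O)Cl | starting material
3 | N-lithio-(S)-4-benzyl-1,3-oxazolidin-2-one (not isolated) | [Li]N1[C@@H](Cc2ccccc2)COC1=O | intermediate
4 | (S)-4-benzyl-3-(3-methylbut-2-enoyl)-1,3-oxazolidin-2-one | CC(C)=CC(=O)N1[C@@H](Cc2ccccc2)COC1=O | intermediate
5 | 1-bromo-3-methylbut-2-ene | CC(C)=CCBr | starting material
6 | sodium (Z)-dienolate of 4 (not isolated) | C=C(C)/C=C(\[O-])N1[C@@H](Cc2ccccc2)COC1=O.[Na+] | intermediate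
7 | (S)-4-benzyl-3-[(2S)-5-methyl-2-(prop-1-en-2-yl)hex-4-enoyl]-1,3-oxazolidin-2-one | C=C(C)[C@H](CC=C(C)C)C(=O)N1[C@@H](Cc2ccccc2)COC1=O | intermediate
8 | (2S)-5-methyl-2-(prop-1-en-2-yl)hex-4-en-1-ol | C=C(C)[C@H](CC=C(C)C)CO | intermediate
9 | (3S)-3-(iodomethyl)-2,6-dimethylhepta-1,5-diene | C=C(C)[C@H](CC=C(C)C)CI | intermediate
10 | 5-methoxybenzene-1,3-diol | COc1cc(O)cc(O)c1 | starting material
11 | 1-methoxy-3,5-bis(methoxymethoxy)benzene | COCOc1cc(OC)cc(OCOC)c1 | intermediate
12 | [4-methoxy-2,6-bis(methoxymethoxy)phenyl]lithium (not isolated) | [Li]c1c(OCOC)cc(OC)cc1OCOC | intermediate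
13 | 2-iodo-5-methoxy-1,3-bis(methoxymethoxy)benzene | COCOc1cc(OC)cc(OCOC)c1I | intermediate
14 | [(2S)-5-methyl-2-(prop-1-en-2-yl)hex-4-en-1-yl]zinc iodide (not isolated) | C=C(C)[C@H](CC=C(C)C)C[Zn]I | intermediate
15 | 5-methoxy-1,3-bis(methoxymethoxy)-2-[(2R)-5-methyl-2-(prop-1-en-2-yl)hex-4-en-1-yl]benzene | C=C(C)[C@H](CC=C(C)C)Cc1c(OCOC)cc(OC)cc1OCOC | intermediate
16 | 2-{(2S)-2-[(3,3-dimethyloxiran-2-yl)methyl]-3-methylbut-3-en-1-yl}-5-methoxy-1,3-bis(methoxymethoxy)benzene, oxirane CH unspecified | C=C(C)[C@H](CC1OC1(C)C)Cc1c(OCOC)cc(OC)cc1OCOC | intermediate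
17 | (5R)-5-{[4-methoxy-2,6-bis(methoxymethoxy)phenyl]methyl}-2,6-dimethylhept-6-en-2-ol | C=C(C)[C@H](CCC(C)(C)O)Cc1c(OCOC)cc(OC)cc1OCOC | intermediate
18 | (5R)-5-{[3-iodo-4-methoxy-2,6-bis(methoxymethoxy)phenyl]methyl}-2,6-dimethylhept-6-en-2-ol | C=C(C)[C@H](CCC(C)(C)O)Cc1c(OCOC)cc(OC)c(I)c1OCOC | intermediate
19 | tris(trimethylsilyl) ether of the iodoresorcinol triol: both aryl O and the tertiary O silylated (not isolated) | C=C(C)[C@H](CCC(C)(C)O[Si](C)(C)C)Cc1c(O[Si](C)(C)C)cc(OC)c(I)c1O[Si](C)(C)C | intermediate
20 | 4-iodo-5-methoxy-2-{(2R)-5-methyl-2-(prop-1-en-2-yl)-5-[(trimethylsilyl)oxy]hexyl}benzene-1,3-diol | C=C(C)[C@H](CCC(C)(C)O[Si](C)(C)C)Cc1c(O)cc(OC)c(I)c1O | intermediate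
21 | 6-iodo-5-methoxy-2-{(2R)-5-methyl-2-(prop-1-en-2-yl)-5-[(trimethylsilyl)oxy]hexyl}-3-[(triisopropylsilyl)oxy]phenol | C=C(C)[C@H](CCC(C)(C)O[Si](C)(C)C)Cc1c(O[Si](C(C)C)(C(C)C)C(C)C)cc(OC)c(I)c1O | intermediate
22 | 4-hydroxy-2-methoxybenzaldehyde | COc1cc(O)ccc1C=O | starting material
23 | 2-methoxy-4-[(triisopropylsilyl)oxy]benzaldehyde | COc1cc(O[Si](C(C)C)(C(C)C)C(C)C)ccc1C=O | intermediate
24 | (4-ethynyl-3-methoxyphenoxy)triisopropylsilane | C#Cc1ccc(O[Si](C(C)C)(C(C)C)C(C)C)cc1OC | intermediate
25 | carbon monoxide | [C-]#[O+] | starting material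
26 | ortho-hydroxyaryl ynone: ring A C4a–C(=O)–C≡C–ring B (not isolated) | C=C(C)[C@H](CCC(C)(C)O[Si](C)(C)C)Cc1c(O[Si](C(C)C)(C(C)C)C(C)C)cc(OC)c(C(=O)C#Cc2ccc(O[Si](C(C)C)(C(C)C)C(C)C)cc2OC)c1O | intermediate
27 | β-(diethylamino)enone from addition of Et2NH to 26, alkene geometry unspecified (not isolated) | C=C(C)[C@H](CCC(C)(C)O[Si](C)(C)C)Cc1c(O[Si](C(C)C)(C(C)C)C(C)C)cc(OC)c(C(=O)C=C(N(CC)CC)c2ccc(O[Si](C(C)C)(C(C)C)C(C)C)cc2OC)c1O | intermediate
28 | 5-methoxy-2-{2-methoxy-4-[(triisopropylsilyl)oxy]phenyl}-8-{(2R)-5-methyl-2-(prop-1-en-2-yl)-5-[(trimethylsilyl)oxy]hexyl}-7-[(triisopropylsilyl)oxy]-4H-chromen-4-one | C=C(C)[C@H](CCC(C)(C)O[Si](C)(C)C)Cc1c(O[Si](C(C)C)(C(C)C)C(C)C)cc(OC)c2c1OC(c1ccc(O[Si](C(C)C)(C(C)C)C(C)C)cc1OC)=CC2=O | intermediate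
29 | (2S)-4-{[diethoxy(methyl)silyl]oxy}-2H-chromene (silyl enol ether of 30, not isolated) | C=C(C)[C@H](CCC(C)(C)O[Si](C)(C)C)Cc1c(O[Si](C(C)C)(C(C)C)C(C)C)cc(OC)c2c1O[C@H](c1ccc(O[Si](C(C)C)(C(C)C)C(C)C)cc1OC)C=C2O[Si](C)(OCC)OCC | intermediate
30 | (2S)-5-methoxy-2-{2-methoxy-4-[(triisopropylsilyl)oxy]phenyl}-8-{(2R)-5-methyl-2-(prop-1-en-2-yl)-5-[(trimethylsilyl)oxy]hexyl}-7-[(triisopropylsilyl)oxy]-2,3-dihydro-4H-chromen-4-one | C=C(C)[C@H](CCC(C)(C)O[Si](C)(C)C)Cc1c(O[Si](C(C)C)(C(C)C)C(C)C)cc(OC)c2c1O[C@H](c1ccc(O[Si](C(C)C)(C(C)C)C(C)C)cc1OC)CC2=O | intermediate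
31 | (2S)-7-hydroxy-2-(4-hydroxy-2-methoxyphenyl)-8-[(2R)-5-hydroxy-5-methyl-2-(prop-1-en-2-yl)hexyl]-5-methoxy-2,3-dihydro-4H-chromen-4-one | C=C(C)[C@H](CCC(C)(C)O)Cc1c(O)cc(OC)c2c1O[C@H](c1ccc(O)cc1OC)CC2=O | target

**Count and risks**

Total: 17 steps. Longest linear sequence: 13 steps (1–4, 7–12, 15–17).

Step 16. Hydride transfer to the electron-rich, doubly donor-substituted chromone may stall, or the ligand may discriminate the two faces of C2 poorly. The fallback sets out from 28 and returns at 30. The more reactive achiral copper hydride made from Cu(OAc)2, 1,2-bis(diphenylphosphino)benzene and (EtO)2MeSiH would reduce C2=C3 without stereocontrol, giving 30 together with its C2 epimer, the (2R)-flavanone F1. The pair would then be resolved kinetically by asymmetric transfer hydrogenation with RhCl(Cp*)[(R,R)-TsDPEN] and HCO2H/Et3N, the antipode of the catalyst being chosen so that the (2R)-ketone is reduced to the cis-(2R,4R)-flavan-4-ol F2 while the (2S)-ketone 30 is left and separated by chromatography.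

Step 15. Oxidative addition at the doubly ortho-substituted, electron-rich C–I bond may be slow; the aroylpalladium species may be intercepted by diethylamine (amide formation); coupling may occur without CO insertion; or palladium hydride may shift the isopropenyl double bond. The fallback sets out from 21 and 24 and returns at 28, bringing C4 in as an acyl electrophile instead of CO. Alkyne 24 is deprotonated with n-BuLi to the lithium acetylide F3 and acylated with N-methoxy-N-methylcarbamoyl chloride to the Weinreb amide F4. Iodophenol 21 is treated with MeLi (phenol) and then t-BuLi (iodine–lithium exchange) at −78 °C to give the dilithio species F5, which should add to F4 and give ynone 26 after work-up, here isolated. Diethylamine in EtOH then closes ring C through enaminone 27 to 28.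

Step 12. The two phenols may not be discriminated well enough during silylation, with silyl transfer to the hindered hydroxyl or to both. The fallback sets out from 20 and returns at 28, leaving the phenols undifferentiated until after the annulation. Both are acetylated (Ac2O, Et3N, DMAP) to the diacetate F6. Under the conditions of step 15 diethylamine should cleave both acetates in the flask, and since only the oxygen ortho to the new acyl group can reach C2, the annulation should give the 7-hydroxyflavone F7. Its single phenol is then silylated with i-Pr3SiCl and imidazole to 28.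

**Further compounds**

F1 | step 16 | (2R)-epimer of 30 | C=C(C)[C@H](CCC(C)(C)O[Si](C)(C)C)Cc1c(O[Si](C(C)C)(C(C)C)C(C)C)cc(OC)c2c1O[C@@H](c1ccc(O[Si](C(C)C)(C(C)C)C(C)C)cc1OC)CC2=O
F2 | step 16 | cis-(2R,4R)-flavan-4-ol from reduction of F1 at C4 | C=C(C)[C@H](CCC(C)(C)O[Si](C)(C)C)Cc1c(O[Si](C(C)C)(C(C)C)C(C)C)cc(OC)c2c1O[C@@H](c1ccc(O[Si](C(C)C)(C(C)C)C(C)C)cc1OC)C[C@H]2O
F3 | step 15 | lithium acetylide of 24 | [Li]C#Cc1ccc(O[Si](C(C)C)(C(C)C)C(C)C)cc1OC
F4 | step 15 | N-methoxy-N-methyl-3-{2-methoxy-4-[(triisopropylsilyl)oxy]phenyl}prop-2-ynamide | CON(C)C(=O)C#Cc1ccc(O[Si](C(C)C)(C(C)C)C(C)C)cc1OC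
F5 | step 15 | dilithio derivative of 21 (lithium phenoxide, lithium at the former C–I carbon) | C=C(C)[C@H](CCC(C)(C)O[Si](C)(C)C)Cc1c(O[Si](C(C)C)(C(C)C)C(C)C)cc(OC)c([Li])c1O[Li]
F6 | step 12 | 4-iodo-5-methoxy-2-{(2R)-5-methyl-2-(prop-1-en-2-yl)-5-[(trimethylsilyl)oxy]hexyl}-1,3-phenylene diacetate | C=C(C)[C@H](CCC(C)(C)O[Si](C)(C)C)Cc1c(OC(C)=O)cc(OC)c(I)c1OC(C)=O
F7 | step 12 | 7-hydroxy analogue of 28 (free C7 hydroxyl) | C=C(C)[C@H](CCC(C)(C)O[Si](C)(C)C)Cc1c(O)cc(OC)c2c1OC(c1ccc(O[Si](C(C)C)(C(C)C)C(C)C)cc1OC)=CC2=O
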